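Compound numbers are those of the steps below. Ring atoms carry the numbering of the target naphthoate throughout: carboxyl on C2, ring C on C4, oxygens on C6 and C7, C5 peri to C4. The systematic names of 7, 8 and 9 count the ring the other way; their C1, C2, C3, C4 and C8 are C4, C3, C2, C1 and C5 of the target.

## Analysis of the target

Eritrichin (18) is the ester formed between the C2 carboxyl of 4-(3,4-dihydroxyphenyl)-6,7-dihydroxy-2-naphthoic acid and the secondary hydroxyl of (R)-3-(3,4-dihydroxyphenyl)lactic acid. The carbocyclic part is a naphthalene made of the dioxygenated benzo ring A (C4a, C5 to C8, C8a) and ring B (C1 to C4), which carries the carboxyl on C2 and the catechol ring C on C4; it holds no stereocentre. The only stereocentre is the (R)-configured carbinol carbon of the lactate, so there is no relative configuration to control, only one centre to preserve. That centre sits alpha to a free carboxylic acid and bears the acyloxy group, so strong base can epimerize it and hard Lewis acids or nucleophiles can cleave the ester. Three catechols make the free compound prone to air oxidation, above all in base, so the last operation should be neutral and reductive. Two things are hard: placing carboxyl and aryl group 1,3 on ring B with oxygen only on C6 and C7, and uncovering six phenols without harming the ester or the stereocentre. The strategy rests on the fact that rings A, B and C with the C2 carboxyl are two C6–C3 hydroxycinnamate units: ring A with C1, C2 and the carboxyl carbon is one, and ring C with C4 and C3 is the other, which has lost its carboxyl. The units are joined by the bonds C2–C3 and C4–C4a, the pattern that phenol oxidation of a 4-hydroxycinnamate produces.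

## Retrosynthetic reasoning

**18 to 17.** The six phenols and the carboxylic acid of 18 are masked as benzyl ethers and a benzyl ester. Cutting the seven O–benzyl bonds last makes the final forward step a neutral catalytic hydrogenolysis. It touches neither the acyl–oxygen bond nor the (R) centre and frees the catechols only when nothing else remains to be done.

**17 to 14 and 16.** The acyl–oxygen bond of the naphthoate is the one bond joining the flat, achiral half to the half with the stereocentre. Cutting it gives acid 14 and alcohol 16. The forward reaction acylates the oxygen of a secondary alcohol, so the C–O bond at the stereocentre is never broken and the configuration of 16 is carried over. Placing this union one step before the end keeps the stereocentre away from every oxidant, strong base and Lewis acid of the route.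

**16 to 15.** Alcohol 16 is the chiral-pool hydroxy acid salt 15 with its carboxylate and catechol benzylated. No stereocentre has to be made.

**14 to 12 to 11.** The benzyl ethers of 14 are traced back, through the free tetrahydroxy acid 12 and its perbenzylated form 13, to the methyl ethers of 11. The exchange costs two steps but is deliberate. The oxidative chemistry upstream needs methyl ethers, yet they come off only with a hard Lewis acid, which the alpha-acyloxy acid of the target would be unlikely to survive. On 11 there is nothing for that reagent to damage.

**11 to 10.** The two C–Br bonds of 10 (on C5 and on ring C) are put back. The bromine atoms are blocking groups that the dimerization needs. In the forward direction they leave by hydrogenolysis as soon as ring B is aromatic and before any benzyl group is present.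

**10 to 9.** Ring B of 10 is taken back to its 3,4-dihydro level and a carboxyl is placed on C3, giving diacid 9. This converts a 1,3-substituted naphthalene, which no simple dimerization gives, into a 4-aryl-3,4-dihydronaphthalene-2,3-dicarboxylic acid, which a dimerization gives directly. Forward, a hydride acceptor has to remove the C4 hydrogen, and the molecule has to lose the C3 carboxyl rather than the C3 hydrogen. The C2 carboxyl sits on an sp2 carbon and cannot leave.

**9 to 8 to 7.** Ester hydrolysis and O-methylation are reversed. Both esters are hydrolysed together because no choice between them is needed. The phenols of 7 are capped first, so that neither base with air nor the quinone oxidant can turn them back into quinone methides.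

**7 to two molecules of 5 (through 6).** The bonds C2–C3 and C4–C4a are cut. They are the only bonds between the two C6–C3 halves of 7, and cutting them gives the same molecule twice, the brominated hydroxycinnamate 5. Forward, one-electron oxidation of the phenol has to join the two ester-bearing carbons to the bis(quinone methide) 6. One half of 6 must then return to a cinnamate, whose ring closes onto the benzylic carbon of the other half. The bromine of 5 is there to close off the ring position ortho to the phenol, which would otherwise couple with the side chain.

**5 to 4 to 1 and 2.** Ester 5 comes from acid 4. The C=C bond of 4 is cut to aldehyde 1 and the two-carbon donor 2; the forward reaction is a condensation through 3 followed by decarboxylation.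

## Alternatives that were turned down

**Alternative 1: one-carbon ring expansion of an indene.**
- Disconnection: C2 of ring B and its ester are removed, leaving the five-membered ring of 1-(3,4-dimethoxyphenyl)-5,6-dimethoxy-1H-indene (A2).
- Forward key step: the rhodium carbenoid generated from ethyl bromodiazoacetate (A3) with catalytic Rh2(esp)2 cyclopropanates the C2=C3 bond of A2. The bromocyclopropane opens with dehydrobromination to the naphthoate A1, ethyl 4-(3,4-dimethoxyphenyl)-6,7-dimethoxy-2-naphthoate, and saponification of A1 would give 11.
- For it: ring B arrives aromatic and carries only the wanted carboxyl. There are no blocking atoms and no decarboxylation. The oxygen pattern is fixed in A2, so the question of which ring position closes does not arise. On these points it is stronger than the chosen route.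
- Against it: the C1–H of A2 is benzylic twice over and allylic. Base, or the metal, can move the double bond into conjugation with the aryl group, and expansion of that isomer would put the aryl group on C1 next to the ester, a regioisomer of A1 that would be hard to separate. The four methoxy groups offer the electrophilic carbenoid other sites (arene cyclopropanation, C–H insertion). A3 is thermally labile and has to be made and used cold.
- Comparison: A2 needs about four steps, so 11 would be reached in six or seven steps, no fewer than the seven of the chosen route, and steps 8 to 12 would be the same. The chosen route offers one cheap aldehyde used twice and a key step that forms both C–C bonds without a carbenoid or a sensitive reagent.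

**Alternative 2: photoenol Diels–Alder reaction with the chiral acrylate.**
- Disconnection: C1–C2 and C3–C4 of ring B, giving 2-(3,4-dimethoxybenzyl)-4,5-dimethoxybenzaldehyde (A5) as diene precursor and the acrylate A6 of the protected lactate as dienophile.
- Forward key step: ultraviolet irradiation of A5 gives, by 1,5-hydrogen shift, a transient photoenol diene that adds A6 to form the tetralol A4 as a mixture of ring diastereomers. Dehydration and dehydrogenation of A4 would then make the naphthalene.
- For it: this is the most convergent plan. After one C–C bond-forming step every carbon of the target and the ester linkage are in place, and no separate esterification is needed. The usual regiochemistry of photoenol additions (ester next to the carbinol) is the one required. Here it is stronger than the chosen route.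
- Against it: three ring stereocentres are made in A4 only to be destroyed, and the lactate stereocentre can control nothing useful. Dehydration and dehydrogenation have to be run on a molecule that already holds the epimerizable alpha-acyloxy ester. Six methyl ethers must then be cleaved by a hard Lewis acid in the presence of that ester, the operation the chosen route places before the esterification. The aryl group on the diene terminus hinders the cycloaddition, and the photochemical step scales poorly.
- Comparison: with three to four steps for A5 and about three for A6, the count is eleven or twelve, which is no gain. The chosen route offers a stereocentre that enters only after all oxidants, acids and bases have been used.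

**Alternative 3: aryne–pyrone cycloaddition with decarboxylation.**
- Disconnection: C1–C8a and C4–C4a; ring A is added as an aryne to a preformed C1–C4 unit, methyl 6-(3,4-dimethoxyphenyl)-2-oxo-2H-pyran-4-carboxylate (A8).
- Forward key step: fluoride releases the symmetrical aryne from 4,5-dimethoxy-2-(trimethylsilyl)phenyl trifluoromethanesulfonate (A9). The aryne adds across C3 and C6 of A8, and the bridged lactone loses its bridge by decarboxylation to give the naphthoate A7, methyl 4-(3,4-dimethoxyphenyl)-6,7-dimethoxy-2-naphthoate. Saponification of A7 would give 11.
- For it: the aryne is symmetrical, so there is no regiochemical question. Ring B of A7 is aromatic at once, the cycloreversion is irreversible, and no blocking groups are needed. In the directness of ring B formation it is stronger than the chosen route.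
- Against it: A8 is an electron-poor diene (ester on C4, lactone carbonyl) and the aryne is electrophilic. The cycloaddition is therefore mismatched and would need excess aryne, which can oligomerize or add to the electron-rich product A7. Neither A8 (two to three steps) nor A9 (three to four steps) is a bulk chemical.
- Comparison: A7 would take six to eight steps over two branches and 11 one more, against seven linear steps from one aldehyde, and steps 8 to 12 would be unchanged. The chosen route offers cheaper material and both ring B bonds from a single monomer.

Key step: step 3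

Assumption: the sodium salt of (R)-danshensu (15) is taken as a purchasable single enantiomer. Compounds 7, 8 and 9 are racemic; their drawn configuration is relative only and is erased in step 6.

## Route

Step 1
Reactants: 1 5-bromovanillin (3-bromo-4-hydroxy-5-methoxybenzaldehyde); 2 malonic acid
Product: 4 (E)-3-(3-bromo-4-hydroxy-5-methoxyphenyl)acrylic acid (5-bromoferulic acid), via arylidenemalonic acid 3 (not isolated)
Conditions: pyridine, piperidine (cat.), 95 °C; then aq. HCl
Reagents that add atoms: none
Why: Knoevenagel condensation gives 3, which decarboxylates in hot pyridine (Doebner modification) through the less crowded arrangement, so only the (E)-acid is expected; the free phenol is tolerated, as in the standard preparation of ferulic acid from vanillin.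

Step 2
Reactants: 4 (E)-3-(3-bromo-4-hydroxy-5-methoxyphenyl)acrylic acid
Product: 5 methyl (E)-3-(3-bromo-4-hydroxy-5-methoxyphenyl)acrylate (methyl 5-bromoferulate)
Conditions: MeOH, H2SO4 (cat.), reflux
Reagents that add atoms: methanol, CO
Why: Fischer esterification; phenol, aryl bromide and the conjugated double bond are inert to methanolic acid, and the ester is needed because a free carboxyl would trap the quinone methides of step 3 as lactones.

Step 3
Reactants: 5 methyl (E)-3-(3-bromo-4-hydroxy-5-methoxyphenyl)acrylate (two molecules)
Product: 7 dimethyl trans-8-bromo-1-(3-bromo-4-hydroxy-5-methoxyphenyl)-7-hydroxy-6-methoxy-1,2-dihydronaphthalene-2,3-dicarboxylate (racemic), via bis(quinone methide) 6 (not isolated)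
Conditions: FeCl3·6H2O (2.2 equiv, added slowly), acetone–H2O, 0 °C to rt, dilute
Reagents that add atoms: none
Why: Trivalent iron takes one electron from the phenol of 5; the phenoxyl radical carries spin on the side-chain carbon next to the ester, and two radicals combine there (bond C2–C3) to give the bis(quinone methide) 6. One half of 6 loses its acidic proton alpha to the ester and returns to an aromatic cinnamate, whose ring carbon para to the methoxy group (the future C4a) adds to the exocyclic methide carbon of the other half (bond C4–C4a), rearomatizing ring C and closing ring B. This closure is an intramolecular Friedel–Crafts alkylation forming a six-membered ring, 6-exo-trig with respect to the quinone methide C=C bond. The closest known reaction is the FeCl3 or enzymatic oxidation of sinapate esters to 1-aryl-1,2-dihydronaphthalene-2,3-dicarboxylates of the thomasidioate type. Two stereocentres arise, the aryl-bearing C4 and the ester-bearing C3: the aryl group should take the pseudoaxial position to avoid the peri bromine on C5, and the ester on the epimerizable C3 should settle trans to it, so the racemic trans isomer is expected. The step needs coupling between the two ester-bearing carbons rather than at a ring carbon or at oxygen; bromine and methoxy occupy both positions ortho to the phenol oxygen, which excludes side chain to ring coupling and, as in sinapates, hinders attack through the flanked oxygen. It also needs closure para rather than ortho to methoxy; the para position is the more activated, and the ortho position is screened by the in-plane methyl of the methoxy group, which is turned away from the hydrogen-bonded phenol. Slow addition of a small excess of oxidant at high dilution should hold back further oxidation of 7.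

Step 4
Reactants: 7 dimethyl trans-8-bromo-1-(3-bromo-4-hydroxy-5-methoxyphenyl)-7-hydroxy-6-methoxy-1,2-dihydronaphthalene-2,3-dicarboxylate
Product: 8 dimethyl trans-8-bromo-1-(3-bromo-4,5-dimethoxyphenyl)-6,7-dimethoxy-1,2-dihydronaphthalene-2,3-dicarboxylate (racemic)
Conditions: MeI, K2CO3, acetone, reflux
Reagents that add atoms: iodomethane, CI
Why: Williamson etherification of the two phenols; K2CO3 is too weak to deprotonate C3–H, and the methyl ethers stop base with air (step 5) or DDQ (step 6) from reoxidizing the phenols to quinone methides.

Step 5
Reactants: 8 dimethyl trans-8-bromo-1-(3-bromo-4,5-dimethoxyphenyl)-6,7-dimethoxy-1,2-dihydronaphthalene-2,3-dicarboxylate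
Product: 9 trans-8-bromo-1-(3-bromo-4,5-dimethoxyphenyl)-6,7-dimethoxy-1,2-dihydronaphthalene-2,3-dicarboxylic acid (racemic)
Conditions: NaOH (aq., excess), MeOH–THF, 65 °C, N2; then 1 M HCl
Reagents that add atoms: sodium hydroxide, [Na+].[OH-]
Why: Saponification of both esters; the saturated ester on C3 should react first, and its carboxylate then suppresses deprotonation at C3, so the C1=C2 double bond should stay in place while the slower conjugated C2 ester is cleaved. No selectivity between the esters is needed, because only the carboxyl on the sp3 carbon can leave in step 6.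

Step 6
Reactants: 9 trans-8-bromo-1-(3-bromo-4,5-dimethoxyphenyl)-6,7-dimethoxy-1,2-dihydronaphthalene-2,3-dicarboxylic acid
Product: 10 5-bromo-4-(3-bromo-4,5-dimethoxyphenyl)-6,7-dimethoxy-2-naphthoic acid
Conditions: DDQ (1.3 equiv), 1,4-dioxane, 80 °C
Reagents that add atoms: none
Why: Oxidative decarboxylation of a dihydroaromatic acid: DDQ abstracts hydride from C4–H, which is benzylic to rings A and C and para to a methoxy group on each, and the cation, beta to the C3 carboxyl, loses CO2 to give aromatic ring B. The C2 carboxyl is on an sp2 carbon and stays, which leaves carboxyl and aryl group 1,3 as in the target.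

Step 7
Reactants: 10 5-bromo-4-(3-bromo-4,5-dimethoxyphenyl)-6,7-dimethoxy-2-naphthoic acid
Product: 11 4-(3,4-dimethoxyphenyl)-6,7-dimethoxy-2-naphthoic acid
Conditions: H2 (1 atm), 10% Pd/C, NaOAc (3 equiv), MeOH–THF, rt; then dilute HCl
Reagents that add atoms: none
Why: Catalytic hydrodehalogenation of both aryl C–Br bonds with NaOAc as scavenger for HBr; methyl ethers, the acid and the naphthalene are inert at 1 atm and room temperature, and the blocking atoms are removed before any benzyl group is present.

Step 8
Reactants: 11 4-(3,4-dimethoxyphenyl)-6,7-dimethoxy-2-naphthoic acid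
Product: 12 4-(3,4-dihydroxyphenyl)-6,7-dihydroxy-2-naphthoic acid
Conditions: BBr3 (8 equiv), CH2Cl2, −78 °C to rt; then ice water, under Ar
Reagents that add atoms: none
Why: Lewis-acid cleavage of the four aryl methyl ethers (boron coordinates the ether oxygen, bromide attacks the methyl group); the carboxylic acid is only converted to an acyloxyborane that water returns. The step is placed here because the molecule has no ester linkage and no stereocentre yet.

Step 9
Reactants: 12 4-(3,4-dihydroxyphenyl)-6,7-dihydroxy-2-naphthoic acid
Product: 14 6,7-bis(benzyloxy)-4-[3,4-bis(benzyloxy)phenyl]-2-naphthoic acid, via benzyl ester 13 (not isolated)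
Conditions: BnBr (5.5 equiv), K2CO3, DMF, 60 °C, Ar; then aq. NaOH, MeOH–THF, 60 °C; then 1 M HCl
Reagents that add atoms: benzyl bromide, BrCc1ccccc1; sodium hydroxide, [Na+].[OH-]
Why: Williamson benzylation of the four phenoxides and the carboxylate gives 13; hydroxide added to the same flask saponifies the benzyl ester and leaves the aryl benzyl ethers, so the acid is obtained with protecting groups that hydrogenolysis removes.

Step 10
Reactants: 15 sodium (R)-3-(3,4-dihydroxyphenyl)-2-hydroxypropanoate (sodium salt of (R)-danshensu)
Product: 16 benzyl (R)-3-[3,4-bis(benzyloxy)phenyl]-2-hydroxypropanoate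
Conditions: BnBr (3.2 equiv), K2CO3 (2.5 equiv), DMF, rt, Ar
Reagents that add atoms: benzyl bromide, BrCc1ccccc1
Why: O-alkylation of the carboxylate and of the two phenoxides; K2CO3 does not deprotonate the secondary alcohol, which stays free. No bond to the stereocentre is touched, and its alpha hydrogen is not acidic enough to exchange under these conditions.

Step 11
Reactants: 14 6,7-bis(benzyloxy)-4-[3,4-bis(benzyloxy)phenyl]-2-naphthoic acid; 16 benzyl (R)-3-[3,4-bis(benzyloxy)phenyl]-2-hydroxypropanoate
Product: 17 (R)-1-(benzyloxy)-3-[3,4-bis(benzyloxy)phenyl]-1-oxopropan-2-yl 6,7-bis(benzyloxy)-4-[3,4-bis(benzyloxy)phenyl]-2-naphthoate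
Conditions: DCC (1.2 equiv), DMAP (0.2 equiv), CH2Cl2, 0 °C to rt
Reagents that add atoms: none
Why: Steglich esterification: DCC activates the unhindered naphthoic acid (hydrogens on C1 and C3) and DMAP passes the acyl group to the secondary alcohol. The C–O bond at the stereocentre is not broken, so the (R) configuration of 16 is retained, and the mild base should not epimerize the product.

Step 12
Reactants: 17 (R)-1-(benzyloxy)-3-[3,4-bis(benzyloxy)phenyl]-1-oxopropan-2-yl 6,7-bis(benzyloxy)-4-[3,4-bis(benzyloxy)phenyl]-2-naphthoate
Product: 18 eritrichin, (R)-3-(3,4-dihydroxyphenyl)-2-{[4-(3,4-dihydroxyphenyl)-6,7-dihydroxy-2-naphthoyl]oxy}propanoic acid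
Conditions: H2 (1 atm), 10% Pd/C, THF–MeOH, rt; filtration and evaporation under Ar
Reagents that add atoms: none
Why: Catalytic hydrogenolysis of six aryl benzyl ethers and the benzyl ester; the alkyl oxygen of the naphthoate is homobenzylic, so that ester is not cleaved. The neutral medium leaves the stereocentre alone and frees the catechols without base or oxidant.

## Compound list

1 | 5-bromovanillin (3-bromo-4-hydroxy-5-methoxybenzaldehyde) | COc1cc(C=O)cc(Br)c1O | starting material
2 | malonic acid | OC(=O)CC(=O)O | starting material
3 | 2-(3-bromo-4-hydroxy-5-methoxybenzylidene)malonic acid | COc1cc(C=C(C(=O)O)C(=O)O)cc(Br)c1O | intermediate (not isolated)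
4 | (E)-3-(3-bromo-4-hydroxy-5-methoxyphenyl)acrylic acid | COc1cc(/C=C/C(=O)O)cc(Br)c1O | intermediate
5 | methyl (E)-3-(3-bromo-4-hydroxy-5-methoxyphenyl)acrylate | COC(=O)/C=C/c1cc(OC)c(O)c(Br)c1 | intermediate
6 | dimethyl 2,3-bis[(3-bromo-5-methoxy-4-oxocyclohexa-2,5-dien-1-ylidene)methyl]butanedioate (mixture of diastereomers) | COC(=O)C(C=C1C=C(OC)C(=O)C(Br)=C1)C(C=C1C=C(OC)C(=O)C(Br)=C1)C(=O)OC | intermediate (not isolated)
7 | dimethyl trans-8-bromo-1-(3-bromo-4-hydroxy-5-methoxyphenyl)-7-hydroxy-6-methoxy-1,2-dihydronaphthalene-2,3-dicarboxylate (racemic, one enantiomer drawn) | COC(=O)C1=Cc2cc(OC)c(O)c(Br)c2[C@H](c2cc(OC)c(O)c(Br)c2)[C@H]1C(=O)OC | intermediate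
8 | dimethyl trans-8-bromo-1-(3-bromo-4,5-dimethoxyphenyl)-6,7-dimethoxy-1,2-dihydronaphthalene-2,3-dicarboxylate (racemic, one enantiomer drawn) | COC(=O)C1=Cc2cc(OC)c(OC)c(Br)c2[C@H](c2cc(OC)c(OC)c(Br)c2)[C@H]1C(=O)OC | intermediate
9 | trans-8-bromo-1-(3-bromo-4,5-dimethoxyphenyl)-6,7-dimethoxy-1,2-dihydronaphthalene-2,3-dicarboxylic acid (racemic, one enantiomer drawn) | OC(=O)C1=Cc2cc(OC)c(OC)c(Br)c2[C@H](c2cc(OC)c(OC)c(Br)c2)[C@H]1C(=O)O | intermediate
10 | 5-bromo-4-(3-bromo-4,5-dimethoxyphenyl)-6,7-dimethoxy-2-naphthoic acid | OC(=O)c1cc(-c2cc(OC)c(OC)c(Br)c2)c2c(Br)c(OC)c(OC)cc2c1 | intermediate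
11 | 4-(3,4-dimethoxyphenyl)-6,7-dimethoxy-2-naphthoic acid | OC(=O)c1cc(-c2ccc(OC)c(OC)c2)c2cc(OC)c(OC)cc2c1 | intermediate
12 | 4-(3,4-dihydroxyphenyl)-6,7-dihydroxy-2-naphthoic acid | OC(=O)c1cc(-c2ccc(O)c(O)c2)c2cc(O)c(O)cc2c1 | intermediate
13 | benzyl 6,7-bis(benzyloxy)-4-[3,4-bis(benzyloxy)phenyl]-2-naphthoate | O=C(OCc1ccccc1)c1cc(-c2ccc(OCc3ccccc3)c(OCc3ccccc3)c2)c2cc(OCc3ccccc3)c(OCc3ccccc3)cc2c1 | intermediate (not isolated)
14 | 6,7-bis(benzyloxy)-4-[3,4-bis(benzyloxy)phenyl]-2-naphthoic acid | OC(=O)c1cc(-c2ccc(OCc3ccccc3)c(OCc3ccccc3)c2)c2cc(OCc3ccccc3)c(OCc3ccccc3)cc2c1 | intermediate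
15 | sodium (R)-3-(3,4-dihydroxyphenyl)-2-hydroxypropanoate | [Na+].[O-]C(=O)[C@H](O)Cc1ccc(O)c(O)c1 | starting material
16 | benzyl (R)-3-[3,4-bis(benzyloxy)phenyl]-2-hydroxypropanoate | O=C(OCc1ccccc1)[C@H](O)Cc1ccc(OCc2ccccc2)c(OCc2ccccc2)c1 | intermediate
17 | (R)-1-(benzyloxy)-3-[3,4-bis(benzyloxy)phenyl]-1-oxopropan-2-yl 6,7-bis(benzyloxy)-4-[3,4-bis(benzyloxy)phenyl]-2-naphthoate | O=C(O[C@H](Cc1ccc(OCc2ccccc2)c(OCc2ccccc2)c1)C(=O)OCc1ccccc1)c1cc(-c2ccc(OCc3ccccc3)c(OCc3ccccc3)c2)c2cc(OCc3ccccc3)c(OCc3ccccc3)cc2c1 | intermediate
18 | eritrichin | O=C(O[C@H](Cc1ccc(O)c(O)c1)C(=O)O)c1cc(-c2ccc(O)c(O)c2)c2cc(O)c(O)cc2c1 | target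

## Step count and least certain steps

Total step count: 12. Longest linear sequence: 11 steps (steps 1 to 9, 11 and 12); step 10 is a one-step side branch.

**Step 3 (key step).**
- What may go wrong: the radicals may couple through the phenol oxygen instead of carbon to carbon. Water may capture the bis(quinone methide) before ring closure. The ring may close ortho instead of para to methoxy. The product may be oxidized further, because its ring C phenol is still para to a benzylic hydrogen.
- Fallback: it sets out from 4 and comes back at 7. The free acid 4 is oxidized with FeCl3 in aqueous acetone. Each quinone methide is then captured at once by the carboxyl group of the other half, and the carbon–carbon coupled dimer leaves the oxidizing medium as the cis-fused dilactone 3,6-bis(3-bromo-4-hydroxy-5-methoxyphenyl)tetrahydrofuro[3,4-c]furan-1,4-dione F1. Heating F1 with HCl in methanol should ionize the benzylic C–O bonds; one half eliminates to the cinnamate, the other closes ring B by the same Friedel–Crafts step without any oxidant present, and both carboxyls are esterified in the same pot, giving 7.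

**Step 6.**
- What may go wrong: the cation may lose the C3 proton instead of CO2, which keeps both carboxyls on the aromatized ring. Hydride abstraction may be slow, because in the preferred conformer the C4–H bond lies near the plane of ring A and flattening C4 builds peri strain against the bromine on C5.
- Fallback: it sets out from 9 and comes back at 10, and separates loss of the carboxyl from aromatization. Acetic anhydride closes 9 to the cyclic anhydride 5-bromo-4-(3-bromo-4,5-dimethoxyphenyl)-6,7-dimethoxy-3a,4-dihydronaphtho[2,3-c]furan-1,3-dione F2. The sodium salt of N-hydroxypyridine-2-thione opens F2 at the saturated, more electrophilic carbonyl to the thiohydroxamate half-ester 8-bromo-1-(3-bromo-4,5-dimethoxyphenyl)-6,7-dimethoxy-2-{[(2-thioxopyridin-1(2H)-yl)oxy]carbonyl}-1,2-dihydronaphthalene-3-carboxylic acid F3, which is not isolated. Visible light and tert-butyl thiol (Barton reductive decarboxylation) then remove only the C3 carboxyl, giving 5-bromo-4-(3-bromo-4,5-dimethoxyphenyl)-6,7-dimethoxy-3,4-dihydronaphthalene-2-carboxylic acid F4, possibly together with its 1,4-dihydro isomer. DDQ dehydrogenates either isomer to 10.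

**Step 5.**
- What may go wrong: in hot base the C1=C2 double bond may migrate to C2=C3 before the first ester is cleaved, which would leave no sp3 carboxyl for step 6. The hindered, conjugated C2 ester may also hydrolyse incompletely.
- Fallback: it sets out from 8 and comes back at 10, putting the difficult hydrolysis after aromatization. One equivalent of LiOH in aqueous THF at 0 °C cleaves only the saturated ester, giving the half-ester trans-8-bromo-1-(3-bromo-4,5-dimethoxyphenyl)-6,7-dimethoxy-3-(methoxycarbonyl)-1,2-dihydronaphthalene-2-carboxylic acid F5. DDQ in dioxane converts F5 by the oxidative decarboxylation of step 6 into methyl 5-bromo-4-(3-bromo-4,5-dimethoxyphenyl)-6,7-dimethoxy-2-naphthoate F6. Its aromatic ester can no longer isomerize and is saponified with aqueous NaOH to 10.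

## Further compounds

F1 | step 3 | 3,6-bis(3-bromo-4-hydroxy-5-methoxyphenyl)tetrahydrofuro[3,4-c]furan-1,4-dione (cis-fused, aryl groups exo, racemic, one enantiomer drawn) | O=C1O[C@@H](c3cc(OC)c(O)c(Br)c3)[C@H]2[C@@H]1[C@H](c1cc(OC)c(O)c(Br)c1)OC2=O
F2 | step 6 | 5-bromo-4-(3-bromo-4,5-dimethoxyphenyl)-6,7-dimethoxy-3a,4-dihydronaphtho[2,3-c]furan-1,3-dione (racemic, one enantiomer drawn) | O1C(=O)C2=Cc3cc(OC)c(OC)c(Br)c3[C@H](c3cc(OC)c(OC)c(Br)c3)[C@H]2C1=O
F3 | step 6 | 8-bromo-1-(3-bromo-4,5-dimethoxyphenyl)-6,7-dimethoxy-2-{[(2-thioxopyridin-1(2H)-yl)oxy]carbonyl}-1,2-dihydronaphthalene-3-carboxylic acid (trans, racemic, one enantiomer drawn) | OC(=O)C1=Cc2cc(OC)c(OC)c(Br)c2[C@H](c2cc(OC)c(OC)c(Br)c2)[C@H]1C(=O)On1ccccc1=S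
F4 | step 6 | 5-bromo-4-(3-bromo-4,5-dimethoxyphenyl)-6,7-dimethoxy-3,4-dihydronaphthalene-2-carboxylic acid (racemic) | OC(=O)C1=Cc2cc(OC)c(OC)c(Br)c2C(c2cc(OC)c(OC)c(Br)c2)C1
F5 | step 5 | trans-8-bromo-1-(3-bromo-4,5-dimethoxyphenyl)-6,7-dimethoxy-3-(methoxycarbonyl)-1,2-dihydronaphthalene-2-carboxylic acid (racemic, one enantiomer drawn) | COC(=O)C1=Cc2cc(OC)c(OC)c(Br)c2[C@H](c2cc(OC)c(OC)c(Br)c2)[C@H]1C(=O)O
F6 | step 5 | methyl 5-bromo-4-(3-bromo-4,5-dimethoxyphenyl)-6,7-dimethoxy-2-naphthoate | COC(=O)c1cc(-c2cc(OC)c(OC)c(Br)c2)c2c(Br)c(OC)c(OC)cc2c1
A1 | alternative 1 | ethyl 4-(3,4-dimethoxyphenyl)-6,7-dimethoxy-2-naphthoate | CCOC(=O)c1cc(-c2ccc(OC)c(OC)c2)c2cc(OC)c(OC)cc2c1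
A2 | alternative 1 | 1-(3,4-dimethoxyphenyl)-5,6-dimethoxy-1H-indene (racemic) | COc1ccc(C2C=Cc3cc(OC)c(OC)cc32)cc1OC
A3 | alternative 1 | ethyl bromodiazoacetate | CCOC(=O)C(Br)=[N+]=[N-]
A4 | alternative 2 | (R)-1-(benzyloxy)-3-(3,4-dimethoxyphenyl)-1-oxopropan-2-yl 4-(3,4-dimethoxyphenyl)-1-hydroxy-6,7-dimethoxy-1,2,3,4-tetrahydronaphthalene-2-carboxylate (mixture of ring diastereomers) | O=C(O[C@H](Cc1ccc(OC)c(OC)c1)C(=O)OCc1ccccc1)C1CC(c2ccc(OC)c(OC)c2)c2cc(OC)c(OC)cc2C1O
A5 | alternative 2 | 2-(3,4-dimethoxybenzyl)-4,5-dimethoxybenzaldehyde | COc1ccc(Cc2cc(OC)c(OC)cc2C=O)cc1OC
A6 | alternative 2 | (R)-1-(benzyloxy)-3-(3,4-dimethoxyphenyl)-1-oxopropan-2-yl acrylate | C=CC(=O)O[C@H](Cc1ccc(OC)c(OC)c1)C(=O)OCc1ccccc1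
A7 | alternative 3 | methyl 4-(3,4-dimethoxyphenyl)-6,7-dimethoxy-2-naphthoate | COC(=O)c1cc(-c2ccc(OC)c(OC)c2)c2cc(OC)c(OC)cc2c1
A8 | alternative 3 | methyl 6-(3,4-dimethoxyphenyl)-2-oxo-2H-pyran-4-carboxylate | COC(=O)c1cc(-c2ccc(OC)c(OC)c2)oc(=O)c1
A9 | alternative 3 | 4,5-dimethoxy-2-(trimethylsilyl)phenyl trifluoromethanesulfonate | COc1cc(OS(=O)(=O)C(F)(F)F)c([Si](C)(C)C)cc1OC
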